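**Plan**
- Cuts (germacranolide numbering: ring C1–C10, lactone C6–O–C12, C11=C13, C14 on C10, C15 on C4): the C8–O ester; then C7–C8 of the ten-membered ring; then C7=C11 of the butenolide; then C3–C4. This leaves a C4–C7/C15 iodo-dienol and a C8–C10/C1–C3 enal.
- Enabling feature: the exocyclic C11=C13 methylene sits next to C7, and C8 beside it is a carbinol. C13=C11–C7–C8–O is the homoallylic-alcohol retron of a carbonyl allylation by a 3-(bromomethyl)butenolide that already contains the lactone ring.
- Forward: two three-step fragments are joined at C3–C4; the C1/C10 epoxide is made next, then the butenolide ring (metathesis), then the ten-membered carbocycle last (chromium Barbier closure); an inverting esterification and desilylation finish.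
- Stereochemistry: C6 from catalytic asymmetric alkynylation; 4Z from trans-hydroalumination/iodination; 1(10)E from carboalumination; C3 from CBS reduction; C1/C10 from Shi epoxidation; C7 from C6 and C8 from the chair transition state of the key step, C8 then being inverted by Mitsunobu esterification.

Key step: step 17

Assumption: the ring closure is taken to give the 8S alcohol predicted by the chair transition state, so the inversion needed for the 8R ester is built into step 18.

**Step 1**
Reactants: 1 tert-butyldimethyl(prop-2-yn-1-yloxy)silane; 2 acrolein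
Product: 4 (S)-6-((tert-butyldimethylsilyl)oxy)hex-1-en-4-yn-3-ol, via methylzinc acetylide 3 (not isolated)
Conditions: Me2Zn, (R,R)-ProPhenol (10 mol %), Ph3PO (20 mol %), toluene, 0 °C; slow addition of 2
Reagents that add atoms: none
Why: Zinc/ProPhenol-catalysed enantioselective alkynylation of an enal, in which acetylide 3 should be delivered to the Re face of acrolein (ligand antipode chosen for that face) to set C6 as S in 4 (the same spatial arrangement is 6R in the target after the CIP priorities change).

**Step 2**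
Reactants: 4 (S)-6-((tert-butyldimethylsilyl)oxy)hex-1-en-4-yn-3-ol
Product: 6 (3S,4Z)-6-((tert-butyldimethylsilyl)oxy)-5-iodohexa-1,4-dien-3-ol, via cyclic vinylalanate 5 (not isolated)
Conditions: Red-Al, THF, 0 °C; EtOAc; then I2, THF, −78 to 0 °C
Reagents that add atoms: iodine, II
Why: Hydroxyl-directed trans-hydroalumination puts aluminium on the distal alkyne carbon C4 in the five-membered alanate 5, and iodinolysis with retention should give the Z-iodoalkene, so the future C3 substituent is locked cis to C6 (the 4Z geometry of the target).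

**Step 3**
Reactants: 6 (3S,4Z)-6-((tert-butyldimethylsilyl)oxy)-5-iodohexa-1,4-dien-3-ol
Product: 7 (3S,4Z)-6-((tert-butyldimethylsilyl)oxy)-5-iodo-3-((triethylsilyl)oxy)hexa-1,4-diene
Conditions: TESCl, imidazole, CH2Cl2, 0 °C
Reagents that add atoms: chlorotriethylsilane, CC[Si](Cl)(CC)CC
Why: Standard silylation; the triethylsilyl ether should survive the chromium, oxidation, borane and basic Oxone steps and can later be removed beside tert-butyldimethylsilyl ethers.

**Step 4**
Reactants: 8 but-3-yn-1-ol
Product: 9 1-((but-3-yn-1-yloxy)methyl)-4-methoxybenzene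
Conditions: NaH, PMBCl, Bu4NI (cat.), THF/DMF, 0 °C to rt
Reagents that add atoms: 4-methoxybenzyl chloride, COc1ccc(CCl)cc1
Why: Williamson etherification; the 4-methoxybenzyl ether is chosen because it can be removed oxidatively under neutral conditions next to the allylic bromide and the epoxide in step 15.

**Step 5**
Reactants: 9 1-((but-3-yn-1-yloxy)methyl)-4-methoxybenzene
Product: 12 (E)-6-((4-methoxybenzyl)oxy)-4-methylhex-3-en-1-ol, via alkenyldimethylalane 10 (not isolated), via lithium alkenylalanate 11 (not isolated)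
Conditions: Me3Al, Cp2ZrCl2 (25 mol %), CH2Cl2, 0 °C to rt; n-BuLi, −78 °C; oxirane, THF, −78 to 0 °C
Reagents that add atoms: trimethylaluminium, C[Al](C)C; oxirane, C1CO1
Why: Zirconium-catalysed syn-carboalumination (Negishi) adds methyl to the internal and aluminium to the terminal alkyne carbon, and the butyl ate complex 11 opens oxirane with retention, which fixes the E trisubstituted C1=C10 olefin and adds C2–C3.

**Step 6**
Reactants: 12 (E)-6-((4-methoxybenzyl)oxy)-4-methylhex-3-en-1-ol
Product: 13 (E)-6-((4-methoxybenzyl)oxy)-4-methylhex-3-enal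
Conditions: Dess–Martin periodinane, NaHCO3, CH2Cl2, 0 °C
Reagents that add atoms: none
Why: Dess–Martin oxidation under bicarbonate buffer should give the β,γ-unsaturated aldehyde without migration of the olefin into conjugation; it is used at once.

**Step 7**
Reactants: 7 (3S,4Z)-6-((tert-butyldimethylsilyl)oxy)-5-iodo-3-((triethylsilyl)oxy)hexa-1,4-diene; 13 (E)-6-((4-methoxybenzyl)oxy)-4-methylhex-3-enal
Product: 15 C3-epimeric allylic alcohols (6S; 1(10)E; 4Z), via alkenylchromium dichloride 14 (not isolated)
Conditions: CrCl2 (5 equiv), NiCl2 (2 mol %), DMSO, rt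
Reagents that add atoms: none
Why: Nozaki–Hiyama–Kishi alkenylation, in which Ni(0) inserts into the C–I bond, transmetalation to Cr(III) keeps the Z geometry and the alkenylchromium adds only to the aldehyde under base-free conditions; C3 forms unselectively and is corrected in steps 8 and 9.

**Step 8**
Reactants: 15 C3-epimeric allylic alcohols
Product: 16 Z-enone (C3 ketone, 6S)
Conditions: Dess–Martin periodinane, NaHCO3, CH2Cl2, 0 °C
Reagents that add atoms: none
Why: Dess–Martin oxidation of the secondary allylic alcohol converges both C3 epimers into one enone.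

**Step 9**
Reactants: 16 Z-enone
Product: 17 (3S,6S)-allylic alcohol
Conditions: (R)-Me-CBS (0.5 equiv), catecholborane, toluene, −78 °C
Reagents that add atoms: none
Why: Corey–Bakshi–Shibata reduction; with the α-branched alkenyl group (C4) as the large and the C2 methylene as the small substituent, the (R)-oxazaborolidine should deliver hydride to give 3S (mirror image of the (S)-catalyst/acetophenone model), at a temperature where catecholborane does not hydroborate the olefins.

**Step 10**
Reactants: 17 (3S,6S)-allylic alcohol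
Product: 18 (3S,6S)-C3 tert-butyldimethylsilyl ether
Conditions: TBSOTf, 2,6-lutidine, CH2Cl2, −78 °C
Reagents that add atoms: tert-butyldimethylsilyl triflate, CC(C)(C)[Si](C)(C)OS(=O)(=O)C(F)(F)F
Why: Silylation with the silyl triflate and a hindered base protects the crowded allylic C3 hydroxyl without touching the triethylsilyl ether.

**Step 11**
Reactants: 18 (3S,6S)-C3 tert-butyldimethylsilyl ether
Product: 19 (1R,3S,6S,10R)-1,10-epoxide
Conditions: Shi ketone (D-fructose-derived, 30 mol %), Oxone, K2CO3, Bu4NHSO4, MeCN/DMM/aq. borate buffer, 0 °C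
Reagents that add atoms: Oxone (potassium peroxymonosulfate), [K+].[O-]S(=O)(=O)OO
Why: Shi asymmetric epoxidation; the dioxirane of the D-fructose-derived ketone attacks E-trisubstituted olefins through the spiro transition state to give the R,R epoxide, and it should select the electron-rich C1=C10 olefin over the terminal vinyl group and the hindered 4,5-olefin flanked by three silyloxy-bearing carbons.

**Step 12**
Reactants: 19 (1R,3S,6S,10R)-1,10-epoxide
Product: 20 (1R,3S,6S,10R)-C6 alcohol
Conditions: HF·pyridine, pyridine, THF, 0 °C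
Reagents that add atoms: none
Why: Buffered fluoride desilylation; the secondary triethylsilyl ether should be cleaved well before the tert-butyldimethylsilyl ethers, and the pyridine buffer keeps the trisubstituted epoxide closed.

**Step 13**
Reactants: 20 (1R,3S,6S,10R)-C6 alcohol; 21 2-(bromomethyl)acrylic acid
Product: 22 (1R,3S,6S,10R)-C6 2-(bromomethyl)acrylate
Conditions: DCC, DMAP (cat.), CH2Cl2, 0 °C
Reagents that add atoms: none
Why: Steglich esterification of the bis-allylic C6 alcohol; the acid brings C11, C12 and C13 with the allylic bromide already in place.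

**Step 14**
Reactants: 22 (1R,3S,6S,10R)-C6 2-(bromomethyl)acrylate
Product: 23 (1R,3S,6R,10R)-3-(bromomethyl)butenolide, C8 4-methoxybenzyl ether
Conditions: Grubbs II (10 mol %), CH2Cl2, 40 °C
Reagents that add atoms: none
Why: Ring-closing metathesis of the monosubstituted vinyl group with the 1,1-disubstituted acrylate should give the five-membered butenolide (C7=C11) with loss of ethylene; the trisubstituted 4,5-olefin is too hindered to take part and allylic halides are tolerated by the ruthenium carbene.

**Step 15**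
Reactants: 23 (1R,3S,6R,10R)-3-(bromomethyl)butenolide, C8 4-methoxybenzyl ether
Product: 24 (1R,3S,6R,10R)-C8 primary alcohol
Conditions: DDQ, CH2Cl2/pH 7 buffer, 0 °C
Reagents that add atoms: none
Why: Oxidative cleavage of the 4-methoxybenzyl ether by DDQ (hydride abstraction, then hydrolysis of the oxocarbenium ion) under neutral buffered conditions that should leave the allylic bromide, the epoxide and the silyl ethers intact.

**Step 16**
Reactants: 24 (1R,3S,6R,10R)-C8 primary alcohol
Product: 25 (1R,3S,6R,10R)-C8 aldehyde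
Conditions: Dess–Martin periodinane, NaHCO3, CH2Cl2, 0 °C; filtered and used at once
Reagents that add atoms: none
Why: Dess–Martin oxidation under bicarbonate buffer should form the base-sensitive β,γ-epoxy aldehyde without β-elimination.

**Step 17**
Reactants: 25 (1R,3S,6R,10R)-C8 aldehyde
Product: 27 macrocyclic 8S alcohol (1R,3S,4Z,6R,7R,8S,10R), via allylchromium dichloride 26 (not isolated)
Conditions: CrCl2 (10 equiv), THF, rt, syringe-pump addition of 25 to about 1 mM
Reagents that add atoms: none
Why: Cr(II) reduces the allylic C13–Br bond in two one-electron steps to the σ-allylchromium(III) 26, which adds through its γ-carbon C7 to the tethered C8 aldehyde in a closed six-membered chair transition state and moves the double bond to the exocyclic C11=C13 position. The closest known reaction types are the chromium- or zinc-mediated Barbier additions of 3-(bromomethyl)furan-2(5H)-ones to aldehydes and the chromium-mediated allylation macrocyclisations of 2-(bromomethyl)acrylates that close ten-membered germacranolide rings. The ten-membered carbocycle closes by C7–C8 bond formation as a 10-exo-trig addition to the aldehyde carbonyl; no other ring is formed, the lactone and the epoxide being in place. C7 is controlled by the C6 stereocentre: C8 should bond to the butenolide face anti to the C5 alkenyl substituent, which gives the trans-fused 6R,7R lactone and lets the eight-atom tether span C6 and C7 in a staggered arrangement. C8 is controlled by the chair, in which the ring-fixed E-type γ-substituent (C6) and the tether carbon C9 are both pseudo-equatorial, so the anti adduct (8S, H7 and H8 antiperiplanar) is expected and is inverted in step 18. The step needs γ- over α-attack and aldehyde over lactone or epoxide chemoselectivity, both intrinsic to allylchromium reagents, and cyclisation over oligomerisation, secured by slow addition at high dilution and by the Z-4,5-olefin and trans-epoxide that bend the chain towards the ring.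

**Step 18**
Reactants: 27 macrocyclic 8S alcohol; 28 methacrylic acid
Product: 29 (1R,3S,4Z,6R,7R,8R,10R)-8-methacrylate, 3,15-bis(tert-butyldimethylsilyl) ether
Conditions: PPh3, DIAD, toluene, 0 °C to rt
Reagents that add atoms: none
Why: Mitsunobu esterification; the C8 oxyphosphonium ion should be displaced by methacrylate in an SN2 reaction with inversion (8S to 8R), which installs the ester and corrects C8 in one operation.

**Step 19**
Reactants: 29 (1R,3S,4Z,6R,7R,8R,10R)-8-methacrylate, 3,15-bis(tert-butyldimethylsilyl) ether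
Product: 30 CNP0496616.1
Conditions: HF·pyridine, pyridine, THF, 0 °C to rt
Reagents that add atoms: none
Why: Fluoride-mediated cleavage of both silyl ethers under pyridine-buffered conditions that should spare the epoxide, the methacrylate and the α-methylene lactone.

**Compound list**

1 | tert-butyldimethyl(prop-2-yn-1-yloxy)silane | C#CCO[Si](C)(C)C(C)(C)C | starting material
2 | acrolein (prop-2-enal) | C=CC=O | starting material
3 | methyl[3-((tert-butyldimethylsilyl)oxy)prop-1-yn-1-yl]zinc | C[Zn]C#CCO[Si](C)(C)C(C)(C)C | intermediate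
4 | (S)-6-((tert-butyldimethylsilyl)oxy)hex-1-en-4-yn-3-ol | CC(C)(C)[Si](C)(C)OCC#C[C@H](C=C)O | intermediate
5 | cyclic vinylalanate: sodium 2,2-bis(2-methoxyethoxy)-1,2-oxaaluminol-2-uide ring (O on C6, Al on C4) carrying the 5-vinyl group (S) and the 3-CH2OTBS group | [Na+].COCCO[Al-]1(OCCOC)O[C@@H](C=C)C=C1CO[Si](C)(C)C(C)(C)C | intermediate
6 | (3S,4Z)-6-((tert-butyldimethylsilyl)oxy)-5-iodohexa-1,4-dien-3-ol | I/C(CO[Si](C)(C)C(C)(C)C)=C\[C@H](C=C)O | intermediate
7 | (3S,4Z)-6-((tert-butyldimethylsilyl)oxy)-5-iodo-3-((triethylsilyl)oxy)hexa-1,4-diene | I/C(CO[Si](C)(C)C(C)(C)C)=C\[C@H](C=C)O[Si](CC)(CC)CC | intermediate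
8 | but-3-yn-1-ol | C#CCCO | starting material
9 | 1-((but-3-yn-1-yloxy)methyl)-4-methoxybenzene | C#CCCOCc1ccc(OC)cc1 | intermediate
10 | (E)-[4-((4-methoxybenzyl)oxy)-2-methylbut-1-en-1-yl]dimethylalane | C[Al](C)/C=C(\C)CCOCc1ccc(OC)cc1 | intermediate
11 | lithium butyl[(E)-4-((4-methoxybenzyl)oxy)-2-methylbut-1-en-1-yl]dimethylaluminate | [Li+].CCCC[Al-](C)(C)/C=C(\C)CCOCc1ccc(OC)cc1 | intermediate
12 | (E)-6-((4-methoxybenzyl)oxy)-4-methylhex-3-en-1-ol | COc1ccc(COCC/C(C)=C/CCO)cc1 | intermediate
13 | (E)-6-((4-methoxybenzyl)oxy)-4-methylhex-3-enal | COc1ccc(COCC/C(C)=C/CC=O)cc1 | intermediate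
14 | alkenylchromium(III) dichloride from 7 (Cr in place of I, Z, 6S) | Cl[Cr](Cl)/C(CO[Si](C)(C)C(C)(C)C)=C\[C@H](C=C)O[Si](CC)(CC)CC | intermediate
15 | PMBO-C8H2-C9H2-C10(CH3)=C1H-C2H2-C3H(OH)-C4(CH2OTBS)=C5H-C6H(OTES)-C7H=CH2, 1(10)E, 4Z, 6S, both C3 epimers | COc1ccc(COCC/C(C)=C/CC(O)/C(CO[Si](C)(C)C(C)(C)C)=C\[C@H](C=C)O[Si](CC)(CC)CC)cc1 | intermediate
16 | C3 ketone of 15 (Z-enone, 1(10)E, 6S) | COc1ccc(COCC/C(C)=C/CC(=O)/C(CO[Si](C)(C)C(C)(C)C)=C\[C@H](C=C)O[Si](CC)(CC)CC)cc1 | intermediate
17 | (3S,6S)-alcohol: single C3 epimer of 15 | COc1ccc(COCC/C(C)=C/C[C@H](O)/C(CO[Si](C)(C)C(C)(C)C)=C\[C@H](C=C)O[Si](CC)(CC)CC)cc1 | intermediate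
18 | (3S,6S)-C3 tert-butyldimethylsilyl ether of 17 | COc1ccc(COCC/C(C)=C/C[C@H](O[Si](C)(C)C(C)(C)C)/C(CO[Si](C)(C)C(C)(C)C)=C\[C@H](C=C)O[Si](CC)(CC)CC)cc1 | intermediate
19 | (1R,3S,6S,10R)-1,10-epoxide of 18 (trans epoxide, C14 methyl on C10) | COc1ccc(COCC[C@@]2(C)O[C@@H]2C[C@H](O[Si](C)(C)C(C)(C)C)/C(CO[Si](C)(C)C(C)(C)C)=C\[C@H](C=C)O[Si](CC)(CC)CC)cc1 | intermediate
20 | (1R,3S,6S,10R)-C6 alcohol (19 without the triethylsilyl group) | COc1ccc(COCC[C@@]2(C)O[C@@H]2C[C@H](O[Si](C)(C)C(C)(C)C)/C(CO[Si](C)(C)C(C)(C)C)=C\[C@H](C=C)O)cc1 | intermediate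
21 | 2-(bromomethyl)acrylic acid | C=C(CBr)C(=O)O | starting material
22 | (1R,3S,6S,10R)-C6 2-(bromomethyl)acrylate of 20 | COc1ccc(COCC[C@@]2(C)O[C@@H]2C[C@H](O[Si](C)(C)C(C)(C)C)/C(CO[Si](C)(C)C(C)(C)C)=C\[C@H](C=C)OC(=O)C(=C)CBr)cc1 | intermediate
23 | (1R,3S,6R,10R)-3-(bromomethyl)furan-2(5H)-one whose C5 (= C6) carries the Z chain C5H=C4(CH2OTBS)-C3H(OTBS)-C2H2-(C1,C10 epoxide)-C9H2-C8H2-OPMB | COc1ccc(COCC[C@@]2(C)O[C@@H]2C[C@H](O[Si](C)(C)C(C)(C)C)/C(CO[Si](C)(C)C(C)(C)C)=C\[C@H]2OC(=O)C(CBr)=C2)cc1 | intermediate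
24 | C8 primary alcohol of 23 (PMB removed) | OCC[C@@]1(C)O[C@@H]1C[C@H](O[Si](C)(C)C(C)(C)C)/C(CO[Si](C)(C)C(C)(C)C)=C\[C@H]1OC(=O)C(CBr)=C1 | intermediate
25 | C8 aldehyde of 24 | O=CC[C@@]1(C)O[C@@H]1C[C@H](O[Si](C)(C)C(C)(C)C)/C(CO[Si](C)(C)C(C)(C)C)=C\[C@H]1OC(=O)C(CBr)=C1 | intermediate
26 | allylchromium(III) dichloride from 25 (Cr on C13 in place of Br) | O=CC[C@@]1(C)O[C@@H]1C[C@H](O[Si](C)(C)C(C)(C)C)/C(CO[Si](C)(C)C(C)(C)C)=C\[C@H]1OC(=O)C(C[Cr](Cl)Cl)=C1 | intermediate
27 | (1R,3S,4Z,6R,7R,8S,10R)-3,15-bis((tert-butyldimethylsilyl)oxy)-1,10-epoxy-8-hydroxygermacra-4,11(13)-dien-12,6-olide | O[C@H]1C[C@@]2(C)O[C@@H]2C[C@H](O[Si](C)(C)C(C)(C)C)/C(CO[Si](C)(C)C(C)(C)C)=C\[C@H]2OC(=O)C(=C)[C@@H]21 | intermediate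
28 | methacrylic acid | CC(=C)C(=O)O | starting material
29 | (1R,3S,4Z,6R,7R,8R,10R)-3,15-bis((tert-butyldimethylsilyl)oxy)-1,10-epoxy-8-(methacryloyloxy)germacra-4,11(13)-dien-12,6-olide | C=C(C)C(=O)O[C@@H]1C[C@@]2(C)O[C@@H]2C[C@H](O[Si](C)(C)C(C)(C)C)/C(CO[Si](C)(C)C(C)(C)C)=C\[C@H]2OC(=O)C(=C)[C@@H]21 | intermediate
30 | CNP0496616.1: (1R,3S,4Z,6R,7R,8R,10R)-1,10-epoxy-3,15-dihydroxy-8-(methacryloyloxy)germacra-4,11(13)-dien-12,6-olide | C=C(C)C(=O)O[C@@H]1C[C@@]2(C)O[C@@H]2C[C@H](O)/C(CO)=C\[C@H]2OC(=O)C(=C)[C@@H]21 | target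

**Totals**

Total step count: 19.
Longest linear sequence: 16 steps (steps 1–3 or 4–6, then 7–19).

**Steps most likely to fail**

Step 17. The chromium(III) salts may open the trisubstituted epoxide or promote β-elimination of the epoxy aldehyde before the ring closes. Closure may also lose to oligomerisation, or to 1,4-elimination of the allylchromium with lactone opening. The fallback postpones the epoxide until after the ring is closed. It sets out from 18, which is not epoxidised. Buffered HF·pyridine removes the triethylsilyl group to give the C6 alcohol of the 1(10)E-olefin series F1. Steglich esterification with 21 gives the 2-(bromomethyl)acrylate F2, and ring-closing metathesis gives the bromomethylbutenolide 4-methoxybenzyl ether F3. DDQ then gives the primary alcohol F4, and buffered Dess–Martin oxidation gives the β,γ-unsaturated aldehyde F5. Treating F5 with CrCl2 in THF at high dilution should close the ring through the allylchromium species F6 to the macrocyclic 1(10)E,4Z-dienol F7. Epoxidation of F7 with mCPBA/NaHCO3 at 0 °C should attack the outer face of the strained E-1(10) olefin, the course that 1(10)-E germacranolides take to their 1β,10α-epoxides. The electron-poor α-methylene lactone and the hindered, oxygen-flanked 4,5-olefin should not react. This returns to the route at 27.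

Step 18. Activation of the hindered ring carbinol may be slow, E2 elimination towards C7 or C9 may compete, or the phosphine may add to the α-methylene lactone. The fallback separates activation from displacement. It sets out from 27: chloromethanesulfonyl chloride and pyridine at 0 °C give the 8S chloromethanesulfonate F8. Caesium methacrylate (from 28 and Cs2CO3) with 18-crown-6 in toluene at 60 °C should then displace the sulfonate with inversion, returning to the route at 29.

Step 1. Acrolein is small and polymerisable, so enantioface discrimination may be poor or the aldehyde may oligomerise.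

**Further compounds**

F1 | step 17 | (3S,6S)-C6 alcohol of the 1(10)E-olefin series (18 without the triethylsilyl group) | COc1ccc(COCC/C(C)=C/C[C@H](O[Si](C)(C)C(C)(C)C)/C(CO[Si](C)(C)C(C)(C)C)=C\[C@H](C=C)O)cc1
F2 | step 17 | (3S,6S)-C6 2-(bromomethyl)acrylate of F1 | COc1ccc(COCC/C(C)=C/C[C@H](O[Si](C)(C)C(C)(C)C)/C(CO[Si](C)(C)C(C)(C)C)=C\[C@H](C=C)OC(=O)C(=C)CBr)cc1
F3 | step 17 | (3S,6R)-3-(bromomethyl)butenolide of the 1(10)E-olefin series, C8 4-methoxybenzyl ether | COc1ccc(COCC/C(C)=C/C[C@H](O[Si](C)(C)C(C)(C)C)/C(CO[Si](C)(C)C(C)(C)C)=C\[C@H]2OC(=O)C(CBr)=C2)cc1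
F4 | step 17 | C8 primary alcohol of F3 | OCC/C(C)=C/C[C@H](O[Si](C)(C)C(C)(C)C)/C(CO[Si](C)(C)C(C)(C)C)=C\[C@H]1OC(=O)C(CBr)=C1
F5 | step 17 | C8 aldehyde of F4 (β,γ-unsaturated) | O=CC/C(C)=C/C[C@H](O[Si](C)(C)C(C)(C)C)/C(CO[Si](C)(C)C(C)(C)C)=C\[C@H]1OC(=O)C(CBr)=C1
F6 | step 17 | allylchromium(III) dichloride from F5 | O=CC/C(C)=C/C[C@H](O[Si](C)(C)C(C)(C)C)/C(CO[Si](C)(C)C(C)(C)C)=C\[C@H]1OC(=O)C(C[Cr](Cl)Cl)=C1
F7 | step 17 | (1(10)E,3S,4Z,6R,7R,8S)-3,15-bis((tert-butyldimethylsilyl)oxy)-8-hydroxygermacra-1(10),4,11(13)-trien-12,6-olide | O[C@H]1C/C(C)=C/C[C@H](O[Si](C)(C)C(C)(C)C)/C(CO[Si](C)(C)C(C)(C)C)=C\[C@H]2OC(=O)C(=C)[C@@H]21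
F8 | step 18 | 8S chloromethanesulfonate of 27 | ClCS(=O)(=O)O[C@H]1C[C@@]2(C)O[C@@H]2C[C@H](O[Si](C)(C)C(C)(C)C)/C(CO[Si](C)(C)C(C)(C)C)=C\[C@H]2OC(=O)C(=C)[C@@H]21
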